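**Retrosynthetic overview**
- The target is isofraxidin whose O7 carries a C10 chain. The benzene ring and the pyran-2-one ring are bought fused and stay untouched, so only C2'(R) and C3'(R) of the chain have to be created.
- Key disconnection: C2'–C3'. Both carbons bear oxygen (secondary carbinol C2', fully substituted carbinol C3'), so this is a pinacol-type bond between an aldehyde carbon and a ketone-level carbon.
- Enabling feature: the aryloxy group on C1' would be expelled by any negative charge on C2', so C2' must be the electrophile (aryloxyacetaldehyde). The oxygen on C3' is replaced by boron, whose empty p orbital makes C3' a stabilised nucleophile (achiral geminal diboronate CH3–C(Bpin)2–homoprenyl).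
- One copper-catalysed deborylative 1,2-addition forms the bond and both stereocentres from two achiral partners. A stereoretentive C–B oxidation then gives the diol.
- Further disconnections: O7–C1' (Williamson) and C3'–C4' (alkylation of 1,1-diborylethane). No ring is formed anywhere in the route.

Key step: step 4

Remark: chain atoms are called C1' (OCH2) to C8'; the antipode of the phosphoramidite that opens the Si face of the aldehyde is assumed to follow the sense known for 1,1-diborylethane additions and is confirmed in a first run, the other antipode being used if the mirror image forms.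

Step 1
Reactants: 1 isofraxidin (7-hydroxy-6,8-dimethoxy-2H-chromen-2-one); 2 2-bromoethanol
Product: 3 7-(2-hydroxyethoxy)-6,8-dimethoxy-2H-chromen-2-one
Conditions: K2CO3, DMF, 70 °C
Reagents that add atoms: none
Why: Williamson ether synthesis, in which the acidic 7-OH is the only site deprotonated by carbonate and displaces the primary bromide by SN2 while the lactone is inert to carbonate in DMF; no stereocentre is involved.

Step 2
Reactants: 3 7-(2-hydroxyethoxy)-6,8-dimethoxy-2H-chromen-2-one
Product: 4 [(6,8-dimethoxy-2-oxo-2H-chromen-7-yl)oxy]acetaldehyde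
Conditions: Dess–Martin periodinane, CH2Cl2, 0 °C to rt; short silica plug, azeotropic drying (toluene), used fresh
Reagents that add atoms: none
Why: Dess–Martin oxidation stops at the aldehyde under neutral, water-free conditions and touches neither the coumarin C3=C4 bond nor the aryl ethers; no stereocentre is involved.

Step 3
Reactants: 5 2,2'-(ethane-1,1-diyl)bis(4,4,5,5-tetramethyl-1,3,2-dioxaborolane) (1,1-diborylethane); 6 5-bromo-2-methylpent-2-ene
Product: 8 2,2'-(6-methylhept-5-ene-2,2-diyl)bis(4,4,5,5-tetramethyl-1,3,2-dioxaborolane), via lithiated 1,1-diborylethane 7 (not isolated)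
Conditions: LiTMP (from 2,2,6,6-tetramethylpiperidine and n-BuLi), THF, 0 °C; then 6, 0 °C to rt
Reagents that add atoms: none
Why: Alkylation of a geminal diboronate, in which the hindered amide removes the proton flanked by two boron atoms and the doubly stabilised carbanion displaces the primary homoallylic bromide by SN2; the product is achiral and the trisubstituted alkene is a spectator.

Step 4
Reactants: 4 [(6,8-dimethoxy-2-oxo-2H-chromen-7-yl)oxy]acetaldehyde; 8 2,2'-(6-methylhept-5-ene-2,2-diyl)bis(4,4,5,5-tetramethyl-1,3,2-dioxaborolane)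
Product: 11 7-{[(2S,3S)-2-hydroxy-3,7-dimethyl-3-(4,4,5,5-tetramethyl-1,3,2-dioxaborolan-2-yl)oct-6-en-1-yl]oxy}-6,8-dimethoxy-2H-chromen-2-one, via alpha-boryl alkylcopper 9 (not isolated), via lithium alkoxide 10 (not isolated)
Conditions: Cu(MeCN)4PF6 (10 mol %), BINOL-derived N,N-bis(1-phenylethyl)phosphoramidite L* (20 mol %), LiOt-Bu (1.2 equiv), 8 (1.3 equiv), THF, −20 °C, 4 added slowly by syringe pump; then sat. aq NH4Cl
Reagents that add atoms: none
Why: Proposed new method: L*Cu–Ot-Bu removes one of the two enantiotopic Bpin groups of 8 as t-BuO–Bpin to give the tertiary α-boryl alkylcopper 9, whose carbanion character is held by the empty p orbital of the remaining boron, and 9 inserts the C=O of 4 through a four-centre transition state before LiOt-Bu releases the catalyst from the copper alkoxide to leave 10. The closest known reaction type is the copper/phosphoramidite-catalysed enantio- and syn-selective 1,2-addition of 1,1-diborylalkanes RCH(Bpin)2 to aldehydes, and alkoxide-induced deborylation of fully substituted geminal diboronates to tertiary α-boryl carbanions is also known, so the new elements are the fully substituted carbon on copper and the α-aryloxy aliphatic aldehyde. No ring is closed. C2' (R in the final diol, S in 11 only because boron changes the CIP ranking) is set by the ligand, which leaves the Si face of the copper-bound aldehyde open. C3' is set relative to C2': 9 is expected to be configurationally labile because its C–Cu bond is conjugated with boron, so both antipodes drain through the one transition state in which the forming alkoxide oxygen lies gauche to boron (O→B contact, boron next to the aldehyde H), the homoprenyl arm points away from the Cu–O side and the methyl group takes the crowded slot beside CH2OAr, which gives the syn O/B pair. The step needs 1,2-addition to the aldehyde in preference to attack on the lactone carbonyl or C4 of the coumarin, to enolisation of 4 and to B–O syn-elimination of 10, and this is secured by the far higher electrophilicity of the α-aryloxy aldehyde, its slow addition, the hindered base and the low temperature.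

Step 5
Reactants: 11 7-{[(2S,3S)-2-hydroxy-3,7-dimethyl-3-(4,4,5,5-tetramethyl-1,3,2-dioxaborolan-2-yl)oct-6-en-1-yl]oxy}-6,8-dimethoxy-2H-chromen-2-one
Product: 12 7-{[(2R,3R)-2,3-dihydroxy-3,7-dimethyloct-6-en-1-yl]oxy}-6,8-dimethoxy-2H-chromen-2-one
Conditions: NaBO3·4H2O, THF/H2O (1:1), rt; work-up at pH 5 (buffer)
Reagents that add atoms: sodium perborate (tetrahydrate, water of hydration omitted), [Na+].[Na+].O[B-]1(O)OO[B-](O)(O)OO1
Why: Stereoretentive oxidation of a tertiary boronic ester (1,2-shift of C3' from boron to the peroxide oxygen with retention) carries the configuration fixed in step 4 into the carbinol, while the weakly basic perborate leaves the C6'=C7' alkene and the aryl ethers alone, and work-up at pH 5 re-closes any opened (Z)-coumarinate, so the lactone is kept.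

**Compound list**
1 | isofraxidin (7-hydroxy-6,8-dimethoxy-2H-chromen-2-one) | COc1cc2ccc(=O)oc2c(OC)c1O | starting material
2 | 2-bromoethanol | OCCBr | starting material
3 | 7-(2-hydroxyethoxy)-6,8-dimethoxy-2H-chromen-2-one | COc1cc2ccc(=O)oc2c(OC)c1OCCO | intermediate
4 | [(6,8-dimethoxy-2-oxo-2H-chromen-7-yl)oxy]acetaldehyde | COc1cc2ccc(=O)oc2c(OC)c1OCC=O | intermediate
5 | 2,2'-(ethane-1,1-diyl)bis(4,4,5,5-tetramethyl-1,3,2-dioxaborolane) | CC(B1OC(C)(C)C(C)(C)O1)B1OC(C)(C)C(C)(C)O1 | starting material
6 | 5-bromo-2-methylpent-2-ene | CC(C)=CCCBr | starting material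
7 | 1,1-bis(pinacolboryl)ethyllithium | [Li]C(C)(B1OC(C)(C)C(C)(C)O1)B1OC(C)(C)C(C)(C)O1 | intermediate
8 | 2,2'-(6-methylhept-5-ene-2,2-diyl)bis(4,4,5,5-tetramethyl-1,3,2-dioxaborolane) | CC(C)=CCCC(C)(B1OC(C)(C)C(C)(C)O1)B1OC(C)(C)C(C)(C)O1 | intermediate
9 | [6-methyl-2-(pinacolboryl)hept-5-en-2-yl]copper (ligand L* omitted, configurationally labile) | CC(C)=CCCC(C)([Cu])B1OC(C)(C)C(C)(C)O1 | intermediate
10 | lithium alkoxide of 11 | COc1cc2ccc(=O)oc2c(OC)c1OC[C@@H]([O-])[C@](C)(B3OC(C)(C)C(C)(C)O3)CCC=C(C)C.[Li+] | intermediate
11 | 7-{[(2S,3S)-2-hydroxy-3,7-dimethyl-3-(pinacolboryl)oct-6-en-1-yl]oxy}-6,8-dimethoxy-2H-chromen-2-one | COc1cc2ccc(=O)oc2c(OC)c1OC[C@@H](O)[C@](C)(B3OC(C)(C)C(C)(C)O3)CCC=C(C)C | intermediate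
12 | 7-{[(2R,3R)-2,3-dihydroxy-3,7-dimethyloct-6-en-1-yl]oxy}-6,8-dimethoxy-2H-chromen-2-one | COc1cc2ccc(=O)oc2c(OC)c1OC[C@@H](O)[C@](C)(O)CCC=C(C)C | target

Total step count: 5. Longest linear sequence: 4 steps (steps 1, 2, 4 and 5). Step 3 is the one-step side branch.

**Steps most likely to fail**

Step 4 (Proposed new method). Possible failures are:
- slow boron-to-copper exchange at the fully substituted carbon;
- weak discrimination between the methyl and the homoprenyl arm, which erodes C3';
- B–O syn-elimination of the β-boryl alkoxide;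
- enolisation or self-aldol reaction of the aldehyde.

The fallback uses known chemistry, makes the same C2'–C3' bond and completes the chain afterwards. It sets out from 4 and comes back at 12. Copper-catalysed SN2' borylation of but-2-yn-1-yl methyl carbonate with B2pin2 gives 2-(buta-2,3-dien-2-yl)-4,4,5,5-tetramethyl-1,3,2-dioxaborolane F1. Kinetically controlled hydroboration of its terminal C=C with (−)-diisopinocampheylborane (from (+)-α-pinene) gives the γ-boryl-γ-methylallylborane F2, in which the CH2–B(Ipc)2 arm is cis to Bpin. Aldehyde 4 is added at −78 °C. In the chair transition state Bpin sits axial, which gives the syn O/B pair, and the Ipc groups direct attack to the Si face; the product is the diisopinocampheylborinate adduct F3. Oxidation with NaBO3 gives 7-{[(2R,3R)-2,3-dihydroxy-3-methylpent-4-en-1-yl]oxy}-6,8-dimethoxy-2H-chromen-2-one F4. Hydroboration of the vinyl group with 9-BBN gives the B-alkyl-9-BBN F5. A B-alkyl Suzuki–Miyaura coupling with 1-bromo-2-methylprop-1-ene [PdCl2(dppf), K3PO4, DMF/THF/H2O] then gives 12.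

Step 5. Two things may go wrong. The hindered tertiary boronate may oxidise slowly, and under basic peroxide the neighbouring free alkoxide may trigger loss of boron and oxygen together. The fallback takes the alkoxide out of play with a protecting-group detour. It sets out from 11 and comes back at 12. Silylation (TESOTf, 2,6-lutidine, CH2Cl2, −78 °C) gives the triethylsilyl ether boronate F6. Neutral oxidation with trimethylamine N-oxide (THF, 60 °C) gives the triethylsilyl ether carbinol F7 with retention. AcOH/THF/H2O then removes the silyl group to give 12.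

Step 3. The crowded methyl-bearing carbanion may displace the homoallylic bromide only slowly, and E2 elimination then competes. The fallback reverses the order of the two alkylations, so that the congested bond is made with the smallest electrophile, which cannot eliminate. It sets out from 6 and comes back at 8. Bis(pinacolboryl)methane is deprotonated with LiTMP to lithiated bis(pinacolboryl)methane F8. Alkylation of F8 with 6 gives 2,2'-(5-methylhex-4-ene-1,1-diyl)bis(4,4,5,5-tetramethyl-1,3,2-dioxaborolane) F9. A second deprotonation with LiTMP gives its lithio derivative F10, and methyl iodide then gives 8.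

**Further compounds**
F1 | step 4 | 2-(buta-2,3-dien-2-yl)-4,4,5,5-tetramethyl-1,3,2-dioxaborolane | C=C=C(C)B1OC(C)(C)C(C)(C)O1
F2 | step 4 | [3-(pinacolboryl)but-2-en-1-yl]diisopinocampheylborane, CH2B cis to Bpin (E by CIP) | C/C(B1OC(C)(C)C(C)(C)O1)=C/CB([C@@H]1C[C@@H]2C[C@H]([C@H]1C)C2(C)C)[C@@H]1C[C@@H]2C[C@H]([C@H]1C)C2(C)C
F3 | step 4 | diisopinocampheylborinate of the allylboration adduct | COc1cc2ccc(=O)oc2c(OC)c1OC[C@@H](OB([C@@H]3C[C@@H]4C[C@H]([C@H]3C)C4(C)C)[C@@H]3C[C@@H]4C[C@H]([C@H]3C)C4(C)C)[C@](C)(B3OC(C)(C)C(C)(C)O3)C=C
F4 | step 4 | 7-{[(2R,3R)-2,3-dihydroxy-3-methylpent-4-en-1-yl]oxy}-6,8-dimethoxy-2H-chromen-2-one | COc1cc2ccc(=O)oc2c(OC)c1OC[C@@H](O)[C@](C)(O)C=C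
F5 | step 4 | B-alkyl-9-BBN from F4 (hydroxyl groups written free) | COc1cc2ccc(=O)oc2c(OC)c1OC[C@@H](O)[C@](C)(O)CCB3C4CCCC3CCC4
F6 | step 5 | 2'-O-triethylsilyl ether of 11 | COc1cc2ccc(=O)oc2c(OC)c1OC[C@@H](O[Si](CC)(CC)CC)[C@](C)(B3OC(C)(C)C(C)(C)O3)CCC=C(C)C
F7 | step 5 | 2'-O-triethylsilyl ether of 12 | COc1cc2ccc(=O)oc2c(OC)c1OC[C@@H](O[Si](CC)(CC)CC)[C@](C)(O)CCC=C(C)C
F8 | step 3 | bis(pinacolboryl)methyllithium | [Li]C(B1OC(C)(C)C(C)(C)O1)B1OC(C)(C)C(C)(C)O1
F9 | step 3 | 2,2'-(5-methylhex-4-ene-1,1-diyl)bis(4,4,5,5-tetramethyl-1,3,2-dioxaborolane) | CC(C)=CCCC(B1OC(C)(C)C(C)(C)O1)B1OC(C)(C)C(C)(C)O1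
F10 | step 3 | 5-methyl-1,1-bis(pinacolboryl)hex-4-en-1-yllithium | [Li]C(CCC=C(C)C)(B1OC(C)(C)C(C)(C)O1)B1OC(C)(C)C(C)(C)O1
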